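**Plan**

1. Numbering used below (fusicoccane): C1(=O), C2=C3 (C3 bears C16H2OMe), C4, C5, C6(O), C7(CH3), C8(OH), C9, C10(O), C11(CH3), C12(=O), C13=C14(i-Pr).
2. Enabling feature: the oxa ring O–C6–C2–C1(=O)–C11–C10 is a γ-pyrone at the tetrahydro level. C6 and C10 are its electrophilic α-carbons, C2 and C11 its nucleophilic β-carbons.
3. Retrosynthesis: C8 carbonyl reduction; C13=C14 dehydrogenation; C11–C12 (Claisen, ring C); C9–C10 (bridging Michael, oxabicyclo[3.3.1] core); then C5–C6 and C2=C3 together (ring A), back to a flat 2,3,6-trisubstituted 4H-pyran-4-one and 1-(methoxymethyl)cyclopropanol.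
4. Forward: pyranone 7 (five steps), then ring A by a copper-catalysed enantioselective (3+2) annulation with the cyclopropanol-derived zinc homoenolate, then the C7–C9 ring by 1,3-diaxial Michael closure, then ring C by Claisen closure, then enone, ketal removal and reduction.
5. Stereochemistry: only C6 comes from the catalyst. C10 and C11 follow from ring constraints, C7 from equilibration next to the C8 ketone, C8 from hydride attack on the exo face of the bicycle.

Key step: step 7

Assumption: step 7 is written for the phosphoramidite enantiomer that gives (6R)-14.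
Assumption: the side-chain centres C7 and C14 are racemic in 5–7 and are carried as epimer mixtures, written without configuration, until step 10 removes C14 and step 11 fixes C7.

**Route**

Step 1
Reactants: 1 heptane-3,5-dione; 2 methyl 3-methylbutanoate
Product: 3 6,9-dimethyldecane-3,5,7-trione
Conditions: LDA (2.2 equiv), THF, −78 → 0 °C; then 2, 0 °C; aq. HCl
Reagents that add atoms: none
Why: The 1,3-dianion of the symmetrical β-diketone should be acylated by the ester at its terminal α′-carbon (dianion Claisen condensation), which can give only this 1,3,5-triketone.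

Step 2
Reactants: 3 6,9-dimethyldecane-3,5,7-trione
Product: 4 6-ethyl-3-methyl-2-(2-methylpropyl)-4H-pyran-4-one
Conditions: conc. H2SO4, 0 °C → rt
Reagents that add atoms: none
Why: Acid-mediated cyclodehydration of a 1,3,5-triketone is the classical entry to 4-pyranones and allows only one ring.

Step 3
Reactants: 4 6-ethyl-3-methyl-2-(2-methylpropyl)-4H-pyran-4-one
Product: 5 3-methyl-2-(2-methylpropyl)-6-(3-oxobutan-2-yl)-4H-pyran-4-one (racemic)
Conditions: LDA (1.1 equiv), THF, −78 °C; MeC(O)N(OMe)Me; aq. NH4Cl
Reagents that add atoms: N-methoxy-N-methylacetamide, CC(=O)N(C)OC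
Why: Lateral (vinylogous) lithiation of the 2-alkyl-4-pyranone followed by Weinreb acylation should occur at the ethyl CH2, because the planar extended enolate at the isobutyl CH2 suffers allylic strain with the ring methyl.

Step 4
Reactants: 5 3-methyl-2-(2-methylpropyl)-6-(3-oxobutan-2-yl)-4H-pyran-4-one
Product: 6 3-methyl-6-[1-(2-methyl-1,3-dioxolan-2-yl)ethyl]-2-(2-methylpropyl)-4H-pyran-4-one (racemic)
Conditions: HOCH2CH2OH, p-TsOH (cat.), benzene, reflux (Dean–Stark)
Reagents that add atoms: ethylene glycol, OCCO
Why: Acid-catalysed ketalisation takes the saturated ketone only (the pyranone carbonyl is a vinylogous ester) and removes the acidic C7–H/ketone pair before the organometallic steps.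

Step 5
Reactants: 6 3-methyl-6-[1-(2-methyl-1,3-dioxolan-2-yl)ethyl]-2-(2-methylpropyl)-4H-pyran-4-one
Product: 7 methyl 4-methyl-3-{3-methyl-6-[1-(2-methyl-1,3-dioxolan-2-yl)ethyl]-4-oxo-4H-pyran-2-yl}pentanoate (mixture of racemic diastereomers)
Conditions: LDA (1.1 equiv), THF/DMPU, −78 °C; BrCH2CO2Me
Reagents that add atoms: methyl bromoacetate, COC(=O)CBr
Why: Lateral lithiation and alkylation should now occur at the isobutyl CH2 (C14), since the remaining lateral C7–H is tertiary and flanked by the quaternary ketal carbon.

Step 6
Reactants: 8 methyl 2-methoxyacetate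
Product: 9 1-(methoxymethyl)cyclopropan-1-ol
Conditions: EtMgBr (2.4 equiv), Ti(Oi-Pr)4 (0.2 equiv), Et2O/THF, 0 °C → rt; aq. NH4Cl
Reagents that add atoms: ethylmagnesium bromide, CC[Mg]Br
Why: The Kulinkovich reaction converts the ester through a titanacyclopropane into the 1-substituted cyclopropanol, and α-alkoxy esters are suitable substrates.

Step 7
Reactants: 7 methyl 4-methyl-3-{3-methyl-6-[1-(2-methyl-1,3-dioxolan-2-yl)ethyl]-4-oxo-4H-pyran-2-yl}pentanoate; 9 1-(methoxymethyl)cyclopropan-1-ol
Product: 14 methyl 3-[(7aR)-5-(methoxymethyl)-3-methyl-7a-[1-(2-methyl-1,3-dioxolan-2-yl)ethyl]-4-oxo-4,6,7,7a-tetrahydrocyclopenta[b]pyran-2-yl]-4-methylpentanoate (6R), via zinc homoenolate 10 (not isolated), via siloxypyrylium triflate 11 (not isolated), via siloxydiene adduct 12 (not isolated), via silyl aldol 13 (not isolated)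
Conditions: 9 (2.2 equiv), Et2Zn (1.1 equiv), CH2Cl2, 0 °C; 7, TMSOTf (1.1 equiv), CH2Cl2, −78 °C; CuTC (5 mol %), binaphthol bis(1-phenylethyl)phosphoramidite (10 mol %, diastereomer with unlike axial and amine descriptors, enantiomer chosen for the 6R configuration of 14), −78 °C; then TMSOTf (0.5 equiv), −78 → −20 °C; Et3N, aq. NaHCO3
Reagents that add atoms: none
Why: Proposed new method: TMSOTf turns the γ-pyrone into the 4-siloxypyrylium salt 11, the zinc homoenolate 10 (from 9 by O–H metalation and ring opening) transmetalates to a chiral Cu(I)–phosphoramidite complex and delivers C5 to C6, and the resulting 1-alkoxy-3-siloxydiene 12 attacks the pendant C3 ketone through C2 (Zn(II)/TMSOTf-promoted Mukaiyama aldol) before the tertiary β-silyloxy ketone 13 loses silanol to give the C2=C3 enone. The closest known reaction types are the copper-catalysed, silyl-accelerated conjugate addition of zinc homoenolates to enones, copper-catalysed enantioselective additions of organocopper nucleophiles to 4-siloxybenzopyrylium triflates, and the cyclopentene annulation by conjugate addition of a masked homoenolate followed by aldol condensation. Ring A closes in a 5-(enolexo)-exo-trig aldol step, so that overall the cyclopropanol acts as the three-carbon partner (nucleophilic C5, electrophilic C3) and C6=C2 of the pyranone as the two-carbon partner of a formal (3+2) annulation. C6, the only controlled stereocentre, is set by the ligand, which selects one face of the planar pyrylium carbon, while C7 and C14 are uncontrolled here and are reset or removed later. The step needs addition at C6 rather than C10, which the C11 methyl secures (C10=C11 is tetrasubstituted and the more hindered α-carbon), and addition rather than deprotonation of the side-chain C–H, for which the weakly basic zinc/copper reagent at −78 °C is chosen. The siloxydiene 12 should be consumed by the intramolecular aldol at −78 °C before 6π ring opening of this 2H-pyran can erase C6.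

Step 8
Reactants: 14 methyl 3-[(7aR)-5-(methoxymethyl)-3-methyl-7a-[1-(2-methyl-1,3-dioxolan-2-yl)ethyl]-4-oxo-4,6,7,7a-tetrahydrocyclopenta[b]pyran-2-yl]-4-methylpentanoate
Product: 17 oxa-bridged tricyclic keto ester (O bridges C6 and C10 of the eight-membered ring; ring A fused at C2–C6; C1 ketone; C11–H; C8 ethylene ketal; C10 carries CH(i-Pr)CH2CO2Me; 6R,10R), via enol ether 15 (not isolated), via silyl dienol ether 16 (not isolated)
Conditions: TMSOTf (2.5 equiv), i-Pr2NEt (3 equiv), CH2Cl2, −78 → −20 °C; aq. NaHCO3
Reagents that add atoms: none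
Why: Proposed new method: TMSOTf/i-Pr2NEt should open the dioxolane to its less substituted enol ether 15 and silylate the C1 carbonyl, so that C9 adds to the oxocarbenium carbon C10 from the axial C6 side chain through a chair 6-exo-trig transition state (attack at C3 would be 6-endo) and the C8 oxocarbenium re-closes to the dioxolane; this is an intramolecular Mukaiyama–Michael addition whose closest known types are the silyl triflate/amine conversion of ketals into enol ethers and silyl-triflate-promoted additions of enol ethers to 4-pyranone derivatives, and C10 is forced because the three-carbon bridge can span C6 and C10 on one face only.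

Step 9
Reactants: 17 oxa-bridged tricyclic keto ester
Product: 18 tetracyclic diketone ketal (as 17 with ring C closed: C11–C12 bond, C12 ketone, C13H2, C14H(i-Pr); 6R,10R,11R)
Conditions: LiHMDS (2.2 equiv), THF, −78 → −20 °C; AcOH, −78 °C
Reagents that add atoms: none
Why: Kinetic enolisation of the C1 ketone at C11 (its only α-hydrogen) and intramolecular Claisen (Dieckmann-type, 5-exo-trig) acylation by the ester should close ring C on the face of C11 away from the C7–C9 bridge, which sets C11 with the methyl syn to that bridge, while the C8 ketal keeps C9 from competing and excess base holds the product as its C12 enolate.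

Step 10
Reactants: 18 tetracyclic diketone ketal
Product: 19 tetracyclic enone ketal (as 18 with C13=C14; 6R,10R,11R)
Conditions: IBX (2.5 equiv), DMSO/toluene, 70 °C
Reagents that add atoms: none
Why: IBX dehydrogenation of the cyclopentanone can place the double bond only at C13=C14, because C11 is quaternary, and it removes the uncontrolled C14 centre.

Step 11
Reactants: 19 tetracyclic enone ketal
Product: 20 8-oxo compound (8-dehydro-alterbrassicicene C; 6R,7R,10R,11R, where 7R is the spatial arrangement of 7S in the target)
Conditions: 1 M HCl, THF, 40 °C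
Reagents that add atoms: water, O
Why: Acidic hydrolysis of the dioxolane releases the C8 ketone, and acid-catalysed enolisation toward C7 should equilibrate the methyl group into the equatorial position (anti to the ring oxygen, no syn-axial C9–H), which is also the epimer formed by exo-face protonation of the enol.

Step 12
Reactants: 20 8-oxo compound
Product: 21 alterbrassicicene C (6R,7S,8S,10R,11R)
Conditions: NaBH4, MeOH/CH2Cl2, −78 °C; aq. NH4Cl
Reagents that add atoms: none
Why: Borohydride reduction should take the saturated C8 ketone ahead of the two hindered enone carbonyls and from the exo face of the 9-oxabicyclo[3.3.1]nonane (the endo face is covered by the C1 bridge), giving the axial 8S alcohol, while any 7-epimer with an axial methyl is shielded on both faces and is left behind.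

**Compound list**

1 | heptane-3,5-dione | CCC(=O)CC(=O)CC | starting material
2 | methyl 3-methylbutanoate | COC(=O)CC(C)C | starting material
3 | 6,9-dimethyldecane-3,5,7-trione | CCC(=O)CC(=O)C(C)C(=O)CC(C)C | intermediate
4 | 6-ethyl-3-methyl-2-(2-methylpropyl)-4H-pyran-4-one | CCC1=CC(=O)C(C)=C(CC(C)C)O1 | intermediate
5 | 3-methyl-2-(2-methylpropyl)-6-(3-oxobutan-2-yl)-4H-pyran-4-one (racemic) | CC(=O)C(C)C1=CC(=O)C(C)=C(CC(C)C)O1 | intermediate
6 | 3-methyl-6-[1-(2-methyl-1,3-dioxolan-2-yl)ethyl]-2-(2-methylpropyl)-4H-pyran-4-one (racemic) | CC(C1=CC(=O)C(C)=C(CC(C)C)O1)C2(C)OCCO2 | intermediate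
7 | methyl 4-methyl-3-{3-methyl-6-[1-(2-methyl-1,3-dioxolan-2-yl)ethyl]-4-oxo-4H-pyran-2-yl}pentanoate (diastereomer mixture) | COC(=O)CC(C(C)C)C1=C(C)C(=O)C=C(C(C)C2(C)OCCO2)O1 | intermediate
8 | methyl 2-methoxyacetate | COCC(=O)OC | starting material
9 | 1-(methoxymethyl)cyclopropan-1-ol | COCC1(O)CC1 | intermediate
10 | bis(4-methoxy-3-oxobutyl)zinc | COCC(=O)CC[Zn]CCC(=O)COC | intermediate (not isolated)
11 | 2-(1-methoxy-4-methyl-1-oxopentan-3-yl)-3-methyl-6-[1-(2-methyl-1,3-dioxolan-2-yl)ethyl]-4-(trimethylsilyloxy)pyrylium trifluoromethanesulfonate | CC(c1cc(O[Si](C)(C)C)c(C)c(C(CC(=O)OC)C(C)C)[o+]1)C2(C)OCCO2.[O-]S(=O)(=O)C(F)(F)F | intermediate (not isolated)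
12 | 4-(trimethylsilyloxy)-2H-pyran conjugate adduct carrying the 4-methoxy-3-oxobutyl chain at C6 (C6 configured as in 14) | COCC(=O)CC[C@@]1(C(C)C2(C)OCCO2)C=C(O[Si](C)(C)C)C(C)=C(C(CC(=O)OC)C(C)C)O1 | intermediate (not isolated)
13 | ring-A aldol with C3–OSiMe3 and C2–H (C6 configured as in 14) | COCC1(O[Si](C)(C)C)CC[C@]2(C(C)C3(C)OCCO3)OC(C(CC(=O)OC)C(C)C)=C(C)C(=O)C12 | intermediate (not isolated)
14 | methyl 3-[(7aR)-5-(methoxymethyl)-3-methyl-7a-[1-(2-methyl-1,3-dioxolan-2-yl)ethyl]-4-oxo-4,6,7,7a-tetrahydrocyclopenta[b]pyran-2-yl]-4-methylpentanoate (6R; C7/C14 epimer mixture) | COCC1=C2C(=O)C(C)=C(C(CC(=O)OC)C(C)C)O[C@]2(CC1)C(C)C3(C)OCCO3 | intermediate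
15 | enol ether of 14: C8(=C9H2)–O–CH2CH2–OSiMe3 in place of the dioxolane | COCC1=C2C(=O)C(C)=C(C(CC(=O)OC)C(C)C)O[C@]2(CC1)C(C)C(=C)OCCO[Si](C)(C)C | intermediate (not isolated)
16 | trimethylsilyl dienol ether (C1(OSiMe3)=C11) of 17 (6R,10R) | COCC1=C2C(O[Si](C)(C)C)=C(C)[C@]3(C(CC(=O)OC)C(C)C)CC4(OCCO4)C(C)[C@@]2(CC1)O3 | intermediate (not isolated)
17 | oxa-bridged tricyclic keto ester (6R,10R; C7/C11/C14 epimer mixture) | COCC1=C2C(=O)C(C)[C@]3(C(CC(=O)OC)C(C)C)CC4(OCCO4)C(C)[C@@]2(CC1)O3 | intermediate
18 | tetracyclic diketone ketal (6R,10R,11R; C7/C14 epimer mixture) | COCC1=C2C(=O)[C@@]3(C)C(=O)CC(C(C)C)[C@]34CC5(OCCO5)C(C)[C@@]2(CC1)O4 | intermediate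
19 | tetracyclic enone ketal (6R,10R,11R; C7 epimer mixture) | COCC1=C2C(=O)[C@@]3(C)C(=O)C=C(C(C)C)[C@]34CC5(OCCO5)C(C)[C@@]2(CC1)O4 | intermediate
20 | 8-dehydro-alterbrassicicene C (6R,7R,10R,11R) | COCC1=C2C(=O)[C@@]3(C)C(=O)C=C(C(C)C)[C@]34CC(=O)[C@H](C)[C@@]2(CC1)O4 | intermediate
21 | alterbrassicicene C (6R,7S,8S,10R,11R) | COCC1=C2C(=O)[C@@]3(C)C(=O)C=C(C(C)C)[C@]34C[C@H](O)[C@H](C)[C@@]2(CC1)O4 | target

**Step count and risks**

Total step count: 12. Longest linear sequence: 11 steps (steps 1–5 and 7–12, from heptane-3,5-dione); step 6 is a one-step branch.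

Steps most likely to fail:

Step 7 (Proposed new method). What may go wrong:
- uncatalysed addition of the zinc reagent to the pyrylium ion, or unequal catalyst control over the two C7 epimers of 7, so that C6 is formed with low enantiomeric purity;
- proton transfer from the side-chain C–H next to the pyrylium ring to the organometallic;
- ring opening of the siloxydiene before the aldol closure.

Fallback, from 7 and 9, back at 14: the annulation is run stepwise and racemically as a cyclopentene annulation with a masked homoenolate Grignard reagent, and the enantiomers are separated afterwards. Ring opening of 9 with N-bromosuccinimide should give 4-bromo-1-methoxybutan-2-one F1. Ketalisation with ethylene glycol (p-TsOH) should give 2-(2-bromoethyl)-2-(methoxymethyl)-1,3-dioxolane F2, and magnesium the Grignard reagent {2-[2-(methoxymethyl)-1,3-dioxolan-2-yl]ethyl}magnesium bromide F3. Its CuBr·SMe2-catalysed conjugate addition to 7 activated with TBSOTf should give the racemic tert-butyldimethylsilyl dienol ether F4. Catalytic TMSOTf in the same flask should close ring A by attack of C2 on the side-chain dioxolane (silyl enol ether–ketal aldol reaction), giving the 2-silyloxyethyl ether F5. DBU should then give the racemic dienone F6 by β-elimination, and preparative chromatography on a chiral stationary phase delivers 14.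

Step 8 (Proposed new method). What may go wrong:
- conversion of the dienone by the silyl triflate/amine pair into an unreactive silyl polyenol ether (γ-deprotonation at C4) faster than the ketal is opened;
- attack of C9 at C3 instead of C10;
- ionisation of the allylic C6–O bond with loss of configuration at C6.

Fallback, from 14, back at 17: the closure is done through an anionic Michael addition. Hydrolysis of the dioxolane (PPTS, wet acetone) should give the methyl ketone F7. LiHMDS (1.05 equiv, THF, −78 → −40 °C) should form the kinetic methyl enolate, which closes by 6-exo-trig intramolecular Michael addition to C10 to give the bridged diketone F8. Ketalisation with 1,2-bis(trimethylsilyloxy)ethane and catalytic TMSOTf at −78 °C should take the saturated C8 ketone only and return 17.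

Step 11. What may go wrong: the thermodynamic preference between the two C7 epimers may be small (one gauche contact is traded for one syn-axial contact), so that equilibration gives a poor epimer mixture and material is lost at the end.

Fallback, from 19, back at 20: C7 is set kinetically. The hydrolysate, a mixture of 20 and its C7 epimer 7-epi-8-dehydro-alterbrassicicene C F9, is converted into the more substituted trimethylsilyl enol ether F10 (TMSCl, NaI, Et3N, MeCN). Saegusa–Ito oxidation (Pd(OAc)2, MeCN) can eliminate only toward the methyl group, because C6 is quaternary, and should give the exo-methylene enone F11. Conjugate reduction with [(Ph3P)CuH]6 (Stryker's reagent) takes this unhindered enone ahead of the two substituted ones, and protonation of the copper enolate on the exo face returns 20 as the equatorial-methyl epimer.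

**Further compounds**

F1 | step 7 | 4-bromo-1-methoxybutan-2-one | COCC(=O)CCBr
F2 | step 7 | 2-(2-bromoethyl)-2-(methoxymethyl)-1,3-dioxolane | COCC1(CCBr)OCCO1
F3 | step 7 | {2-[2-(methoxymethyl)-1,3-dioxolan-2-yl]ethyl}magnesium bromide | COCC1(CC[Mg]Br)OCCO1
F4 | step 7 | racemic tert-butyldimethylsilyl dienol ether of the conjugate adduct (both ketones as dioxolanes) | COCC1(CCC2(C(C)C3(C)OCCO3)C=C(O[Si](C)(C)C(C)(C)C)C(C)=C(C(CC(=O)OC)C(C)C)O2)OCCO1
F5 | step 7 | racemic ring-A aldol-type ether with C3–OCH2CH2OSi(t-Bu)Me2 and C2–H | COCC1(OCCO[Si](C)(C)C(C)(C)C)CCC2(C(C)C3(C)OCCO3)OC(C(CC(=O)OC)C(C)C)=C(C)C(=O)C12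
F6 | step 7 | racemic 14 | COCC1=C2C(=O)C(C)=C(C(CC(=O)OC)C(C)C)OC2(CC1)C(C)C3(C)OCCO3
F7 | step 8 | methyl ketone from 14 (C8 ketone free; 6R) | COCC1=C2C(=O)C(C)=C(C(CC(=O)OC)C(C)C)O[C@]2(CC1)C(C)C(C)=O
F8 | step 8 | bridged diketone (17 with C8 ketone free; 6R,10R) | COCC1=C2C(=O)C(C)[C@]3(C(CC(=O)OC)C(C)C)CC(=O)C(C)[C@@]2(CC1)O3
F9 | step 11 | 7-epi-8-dehydro-alterbrassicicene C | COCC1=C2C(=O)[C@@]3(C)C(=O)C=C(C(C)C)[C@]34CC(=O)[C@@H](C)[C@@]2(CC1)O4
F10 | step 11 | C7=C8 trimethylsilyl enol ether of 20 | COCC1=C2C(=O)[C@@]3(C)C(=O)C=C(C(C)C)[C@]34CC(O[Si](C)(C)C)=C(C)[C@@]2(CC1)O4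
F11 | step 11 | 7-methylidene-8-oxo enone | COCC1=C2C(=O)[C@@]3(C)C(=O)C=C(C(C)C)[C@]34CC(=O)C(=C)[C@@]2(CC1)O4
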